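**Plan**
Retrosynthesis: cut the two O–Si bonds (7-O and 4'-O), then the C2–C3 bond of ring C (carbene C–H insertion), then the diazo group at C3 (diazo transfer to a methyl ketone), then the O1–C2 bond (aryl benzyl ether), then the C8–geranyl bond.
Forward: ring A arrives complete as 2,4-dihydroxyacetophenone and is C-geranylated at its C3 (future C8) and silylated at its 4-OH (future 7-O). The chelated phenol (future O1) is etherified with the ring B benzyl alcohol, the acetyl group becomes a diazoketone, and ring C is closed last.
Enabling feature: C2 carries both O1 and ring B, so in the open-chain aryl benzyl ether its two C–H bonds are doubly activated (alpha to oxygen, benzylic to an oxygenated arene). C3 sits alpha to the C4 ketone and can be a carbene carbon, and the ortho relation on ring A holds the two carbons 1,6 to each other.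
Stereochemistry: the single stereocentre C2 is set in the ring closure by a chiral dirhodium carboxylate that selects one of the two enantiotopic O–CH2 hydrogens; the E-alkene comes from geranyl bromide.
Helper groups: the diazo group leaves as N2 in the key step; the two silyl ethers come off at the end under buffered fluoride, so that ring C is not opened by base.

Key step: step 6

Whichever antipode of Rh2(PTTL)4 delivers the 2S product is the one used. "Geranyl" means (2E)-3,7-dimethylocta-2,6-dien-1-yl throughout.

**Route**

Step 1
Reactants: 1 2,4-dihydroxyacetophenone; 2 geranyl bromide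
Product: 3 1-(3-geranyl-2,4-dihydroxyphenyl)ethanone
Conditions: KOH (10% aq), 0 °C to rt
Reagents that add atoms: none
Why: Phenoxide C-alkylation in water, where hydrogen bonding to the phenoxide oxygens favours attack through carbon, should occur at C3, the position flanked by both oxygens and the most nucleophilic carbon of the resorcinol-type dianion, and SN2 attack on the primary allylic bromide keeps the E-alkene.

Step 2
Reactants: 3 1-(3-geranyl-2,4-dihydroxyphenyl)ethanone
Product: 4 1-[3-geranyl-2-hydroxy-4-(triisopropylsilyloxy)phenyl]ethanone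
Conditions: TIPSCl (1.05 equiv), imidazole, DMF, rt
Reagents that add atoms: triisopropylsilyl chloride CC(C)[Si](Cl)(C(C)C)C(C)C
Why: Selective O-silylation of the free 4-hydroxyl, because the 2-hydroxyl is held in a hydrogen bond to the acetyl carbonyl and is far less nucleophilic; the bulky triisopropylsilyl ether para to the acyl group is chosen to survive the later enolate and amine-base steps.

Step 3
Reactants: 5 4-(tert-butyldimethylsilyloxy)benzaldehyde
Product: 6 [4-(tert-butyldimethylsilyloxy)phenyl]methanol
Conditions: NaBH4, THF/EtOH, 0 °C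
Reagents that add atoms: none
Why: Borohydride reduction of an aryl aldehyde to the benzylic alcohol, which should leave the aryl silyl ether untouched at 0 °C.

Step 4
Reactants: 4 1-[3-geranyl-2-hydroxy-4-(triisopropylsilyloxy)phenyl]ethanone; 6 [4-(tert-butyldimethylsilyloxy)phenyl]methanol
Product: 7 1-[2-{[4-(tert-butyldimethylsilyloxy)phenyl]methoxy}-3-geranyl-4-(triisopropylsilyloxy)phenyl]ethanone
Conditions: PPh3, DIAD, THF, 0 °C to rt
Reagents that add atoms: none
Why: Mitsunobu etherification of an acidic, chelated phenol by a primary benzylic alcohol, under neutral conditions that spare both silyl ethers, the ketone and the geranyl chain.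

Step 5
Reactants: 7 1-[2-{[4-(tert-butyldimethylsilyloxy)phenyl]methoxy}-3-geranyl-4-(triisopropylsilyloxy)phenyl]ethanone
Product: 9 2-diazo-1-[2-{[4-(tert-butyldimethylsilyloxy)phenyl]methoxy}-3-geranyl-4-(triisopropylsilyloxy)phenyl]ethanone, via trifluoroacetyl diketone 8 (not isolated)
Conditions: LiN(SiMe3)2, THF, −78 °C; CF3CO2CH2CF3; cold 5% aq HCl quench; then MsN3, Et3N, H2O (1 equiv), MeCN, rt
Reagents that add atoms: methanesulfonyl azide CS(=O)(=O)N=[N+]=[N-]; 2,2,2-trifluoroethyl trifluoroacetate O=C(OCC(F)(F)F)C(F)(F)F (its CF3CO group is carried only by 8)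
Why: Regitz-type detrifluoroacetylative diazo transfer: the lithium enolate of the methyl ketone is trifluoroacetylated, and the activated 1,3-diketone 8 takes the diazo group from mesyl azide while the trifluoroacetyl group leaves as the N-mesyl amide, a standard way from aryl methyl ketones to terminal α-diazoketones.

Step 6
Reactants: 9 2-diazo-1-[2-{[4-(tert-butyldimethylsilyloxy)phenyl]methoxy}-3-geranyl-4-(triisopropylsilyloxy)phenyl]ethanone
Product: 10 (2S)-4'-(tert-butyldimethylsilyloxy)-8-geranyl-7-(triisopropylsilyloxy)flavanone
Conditions: Rh2(PTTL)4 (dirhodium tetrakis[N-phthaloyl-tert-leucinate], 2 mol %, enantiomer chosen for the 2S product), 4 Å molecular sieves, CH2Cl2, 0 °C, slow addition of 9 by syringe pump (final 0.01 M)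
Reagents that add atoms: none
Why: Rh2(PTTL)4 expels N2 from 9 to give an electrophilic rhodium carbene at the future C3, which inserts into a C–H bond of the ether methylene five atoms away (the future C2) through a three-centre, hydride-transfer-like transition state with retention at carbon, forming the C3–C2 bond and releasing the catalyst. The closest known reaction type is the chiral dirhodium carboxylate-catalysed intramolecular C–H insertion of ortho-alkoxyaryl α-diazoketones to chroman-4-ones. Ring C closes as a six-membered ring by 1,6-insertion (C3, C4, C4a, C8a, O1 and C2 form the cyclic transition array), and no other ring is formed. The C2 stereocentre is set by the chiral carboxylate ligands, which tell apart the two enantiotopic hydrogens of the O–CH2 group; insertion into the pro-S hydrogen with retention gives 2S. The step needs chemoselectivity for this C–H bond over oxonium ylide formation at O1 and over attack on the geranyl alkenes; the substrate secures it because the C2–H bonds are doubly activated (alpha to O1 and benzylic to the silyloxyphenyl ring), O1 is a hindered aryl ether oxygen made less basic by the ortho acyl group, the near geranyl alkene sits meta to the acyl arm and cannot reach the carbene, and slow addition at high dilution suppresses intermolecular cyclopropanation.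

Step 7
Reactants: 10 (2S)-4'-(tert-butyldimethylsilyloxy)-8-geranyl-7-(triisopropylsilyloxy)flavanone
Product: 11 (2S)-7,4'-dihydroxy-8-geranylflavanone
Conditions: Bu4NF, AcOH (1:1, 2.5 equiv each), THF, 0 °C
Reagents that add atoms: none
Why: Fluoride cleavage of both aryl silyl ethers, buffered with acetic acid so that the phenols are released in protonated form and the base-induced opening of ring C (retro-oxa-Michael, helped by a 4'-phenoxide), which would scramble C2, should not set in.

**Compound list**
1 | 2,4-dihydroxyacetophenone | CC(=O)c1ccc(O)cc1O | starting material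
2 | geranyl bromide, (2E)-1-bromo-3,7-dimethylocta-2,6-diene | CC(C)=CCC/C(C)=C/CBr | starting material
3 | 1-(3-geranyl-2,4-dihydroxyphenyl)ethanone | CC(C)=CCC/C(C)=C/Cc1c(O)ccc(C(C)=O)c1O | intermediate
4 | 1-[3-geranyl-2-hydroxy-4-(triisopropylsilyloxy)phenyl]ethanone | CC(C)=CCC/C(C)=C/Cc1c(O[Si](C(C)C)(C(C)C)C(C)C)ccc(C(C)=O)c1O | intermediate
5 | 4-(tert-butyldimethylsilyloxy)benzaldehyde | O=Cc1ccc(O[Si](C)(C)C(C)(C)C)cc1 | starting material
6 | [4-(tert-butyldimethylsilyloxy)phenyl]methanol | OCc1ccc(O[Si](C)(C)C(C)(C)C)cc1 | intermediate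
7 | 1-[2-{[4-(tert-butyldimethylsilyloxy)phenyl]methoxy}-3-geranyl-4-(triisopropylsilyloxy)phenyl]ethanone | CC(C)=CCC/C(C)=C/Cc1c(O[Si](C(C)C)(C(C)C)C(C)C)ccc(C(C)=O)c1OCc1ccc(O[Si](C)(C)C(C)(C)C)cc1 | intermediate
8 | 4,4,4-trifluoro-1-[2-{[4-(tert-butyldimethylsilyloxy)phenyl]methoxy}-3-geranyl-4-(triisopropylsilyloxy)phenyl]butane-1,3-dione (not isolated) | CC(C)=CCC/C(C)=C/Cc1c(O[Si](C(C)C)(C(C)C)C(C)C)ccc(C(=O)CC(=O)C(F)(F)F)c1OCc1ccc(O[Si](C)(C)C(C)(C)C)cc1 | intermediate
9 | 2-diazo-1-[2-{[4-(tert-butyldimethylsilyloxy)phenyl]methoxy}-3-geranyl-4-(triisopropylsilyloxy)phenyl]ethanone | CC(C)=CCC/C(C)=C/Cc1c(O[Si](C(C)C)(C(C)C)C(C)C)ccc(C(=O)C=[N+]=[N-])c1OCc1ccc(O[Si](C)(C)C(C)(C)C)cc1 | intermediate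
10 | (2S)-4'-(tert-butyldimethylsilyloxy)-8-geranyl-7-(triisopropylsilyloxy)flavanone | CC(C)=CCC/C(C)=C/Cc1c(O[Si](C(C)C)(C(C)C)C(C)C)ccc2c1O[C@H](c1ccc(O[Si](C)(C)C(C)(C)C)cc1)CC2=O | intermediate
11 | (2S)-7,4'-dihydroxy-8-geranylflavanone | CC(C)=CCC/C(C)=C/Cc1c(O)ccc2c1O[C@H](c1ccc(O)cc1)CC2=O | target

**Count and risks**
Total steps: 7. Longest linear sequence: 6 (steps 1, 2, 4, 5, 6, 7).

Step 6 is the most likely to fail. The carbene may be diverted into oxonium ylide formation at O1 followed by a 1,2-shift of the benzyl group. The insertion may also turn stepwise (hydride transfer, then ion-pair collapse), and an acceptor-only carbene may discriminate the enantiotopic hydrogens poorly. The fallback sets out from 4 and comes back at 10. Compound 4 is heated with N,N-dimethylformamide dimethyl acetal (toluene, 90 °C) to give the enaminone (E)-3-(dimethylamino)-1-[3-geranyl-2-hydroxy-4-(triisopropylsilyloxy)phenyl]prop-2-en-1-one F1. Brief exposure of this to dilute acid (aq HCl, CH2Cl2, rt) should cyclise it to 8-geranyl-7-(triisopropylsilyloxy)-4H-chromen-4-one F2. Enantioselective conjugate addition of commercial 4-(tert-butyldimethylsilyloxy)phenylboronic acid to F2 should then give 10. The conditions for it are Pd(OCOCF3)2, 4-tert-butyl-2-(pyridin-2-yl)-4,5-dihydrooxazole in the enantiomeric form that leads to 2S, NH4PF6, H2O, 1,2-dichloroethane, 60 °C.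

Step 1 is the second risk: competing O-alkylation, alkylation at C5 and double alkylation may erode regiocontrol in the phenoxide C-alkylation. The fallback sets out from 2 and comes back at 3. Commercial 1,3-bis(methoxymethoxy)benzene is lithiated between its two acetal oxygens (n-BuLi, THF, 0 °C) and the aryllithium is alkylated with 2 to give 2-geranyl-1,3-bis(methoxymethoxy)benzene F3. A second directed ortho-lithiation (n-BuLi, TMEDA, THF, −78 to 0 °C) and acylation with N-methoxy-N-methylacetamide should give 1-[3-geranyl-2,4-bis(methoxymethoxy)phenyl]ethanone F4. Mild acid (HCl, MeOH, rt) should then remove both methoxymethyl groups and return 3.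

Step 4 is the third risk: the redox condensation may be sluggish at the hindered, hydrogen-bonded phenol flanked by acetyl and geranyl, and the electron-rich benzylic oxyphosphonium may ionise and self-condense. The fallback sets out from 6 and comes back at 7. Alcohol 6 is converted to 4-(tert-butyldimethylsilyloxy)benzyl bromide F5 (CBr4, PPh3, CH2Cl2, 0 °C). The potassium phenoxide of 4 is then alkylated with F5 (K2CO3, Bu4NI cat., acetone, 40 °C) to give 7.

Further compounds
F1 | step 6 | (E)-3-(dimethylamino)-1-[3-geranyl-2-hydroxy-4-(triisopropylsilyloxy)phenyl]prop-2-en-1-one | CC(C)=CCC/C(C)=C/Cc1c(O[Si](C(C)C)(C(C)C)C(C)C)ccc(C(=O)/C=C/N(C)C)c1O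
F2 | step 6 | 8-geranyl-7-(triisopropylsilyloxy)-4H-chromen-4-one | CC(C)=CCC/C(C)=C/Cc1c(O[Si](C(C)C)(C(C)C)C(C)C)ccc2c1occc2=O
F3 | step 1 | 2-geranyl-1,3-bis(methoxymethoxy)benzene | CC(C)=CCC/C(C)=C/Cc1c(OCOC)cccc1OCOC
F4 | step 1 | 1-[3-geranyl-2,4-bis(methoxymethoxy)phenyl]ethanone | CC(C)=CCC/C(C)=C/Cc1c(OCOC)ccc(C(C)=O)c1OCOC
F5 | step 4 | 4-(tert-butyldimethylsilyloxy)benzyl bromide | BrCc1ccc(O[Si](C)(C)C(C)(C)C)cc1
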